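Ring A is cut between a1, the acyl-bearing carbon, and a6. The key step exploits the 2-acylresorcinol pattern of ring A: an acyl group on a1 flanked by hydroxyls on a2 and a6, with a3–a5 unsubstituted, is the pattern of a linear diketo ester. In one operation a base-induced Claisen closure forms the a1–a6 bond and ring A, and acid-induced loss of a sacrificial silyloxy group on a4 aromatises it without an oxidant. The precursor is an open-chain methyl 3-silyloxy-5,7-dioxo ester carrying the eight-carbon tether and the dimethyl-protected catechol ring B, assembled by acylating a methyl ketone enolate with a glutarate half-ester chloride.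

Key step: step 6

Remark: enolates, metal chelates and other salts of a numbered compound are treated as that compound in ionised form and get no number of their own; the silyloxy-bearing carbon is carried as a racemate because step 6 erases it.

Step 1
Reactants: 1 veratrole, 2 monomethyl azelate
Product: 4 methyl 9-(3,4-dimethoxyphenyl)-9-oxononanoate, via acid chloride 3 (not isolated)
Conditions: 2, (COCl)2, DMF (cat.), CH2Cl2, 0 °C to rt, concentrate; then 1, AlCl3 (2.2 equiv), CH2Cl2, 0 °C to rt; ice/aq. HCl
Reagents that add atoms: none
Why: Friedel–Crafts acylation of the electron-rich veratrole by the acid chloride made in the flask should go para to one methoxy group, the most activated and least hindered position, while the methyl ester only complexes AlCl3 and the deactivated aryl ketone formed resists a second acylation.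

Step 2
Reactants: 4 methyl 9-(3,4-dimethoxyphenyl)-9-oxononanoate
Product: 5 methyl 9-(3,4-dimethoxyphenyl)nonanoate
Conditions: Et3SiH (3 equiv), CF3CO2H, rt to 50 °C
Reagents that add atoms: none
Why: Ionic hydrogenation (Kursanov–Parnes reduction) should take the aryl ketone to the methylene, because protonation gives a benzylic cation stabilised by the para-methoxy group that Et3SiH reduces in two hydride transfers, while the aliphatic ester and the aryl ethers are inert to CF3CO2H.

Step 3
Reactants: 5 methyl 9-(3,4-dimethoxyphenyl)nonanoate
Product: 7 10-(3,4-dimethoxyphenyl)decan-2-one, via Weinreb amide 6 (not isolated)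
Conditions: MeNH(OMe)·HCl (1.5 equiv), i-PrMgCl (3 equiv), THF, −20 to −10 °C; then MeMgBr (2.5 equiv), 0 °C; aq. HCl
Reagents that add atoms: methylmagnesium bromide, C[Mg]Br
Why: Aminolysis of the ester by the magnesium amide of N,O-dimethylhydroxylamine gives the Weinreb amide, whose chelated tetrahedral adduct with MeMgBr cannot collapse before work-up, so the Weinreb ketone synthesis should stop at the methyl ketone.

Step 4
Reactants: 8 3-(tert-butyldimethylsilyloxy)glutaric anhydride
Product: 9 rac-3-(tert-butyldimethylsilyloxy)-5-methoxy-5-oxopentanoic acid
Conditions: MeOH (5 equiv), DMAP (cat.), CH2Cl2, rt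
Reagents that add atoms: methanol, CO
Why: Nucleophile-catalysed alcoholysis of a cyclic anhydride opens the ring once and stops at the half-ester because the carboxylate formed is unreactive; methanol attacks the two enantiotopic carbonyls equally, so the new stereocentre at C3 forms as a racemate, which is harmless since step 6 erases it.

Step 5
Reactants: 7 10-(3,4-dimethoxyphenyl)decan-2-one, 9 rac-3-(tert-butyldimethylsilyloxy)-5-methoxy-5-oxopentanoic acid
Product: 11 methyl rac-3-(tert-butyldimethylsilyloxy)-15-(3,4-dimethoxyphenyl)-5,7-dioxopentadecanoate, via half-ester chloride 10 (not isolated)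
Conditions: 9, Me2C=C(Cl)NMe2, CH2Cl2, 0 °C to rt, concentrate; 7 (2.1 equiv), LiN(i-Pr)2 (2.05 equiv), THF, −78 °C; then 10 in THF, −78 °C; 1 M aq. HCl, 0 °C
Reagents that add atoms: none
Why: Kinetic deprotonation of the methyl ketone at −78 °C gives the less substituted lithium enolate, whose crossed Claisen C-acylation by the acid chloride (made under neutral conditions that spare the silyl ether) is far faster than attack at the methyl ester; the second equivalent of enolate takes up the acidic proton of the 1,3-diketone, which shields the product from a second acylation and returns ketone 7 for recovery.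

Step 6
Reactants: 11 methyl rac-3-(tert-butyldimethylsilyloxy)-15-(3,4-dimethoxyphenyl)-5,7-dioxopentadecanoate
Product: 13 1-(2,6-dihydroxyphenyl)-9-(3,4-dimethoxyphenyl)nonan-1-one, via silyloxy acylcyclohexanedione 12 (not isolated)
Conditions: KOt-Bu (1.05 equiv), THF, 0 to 40 °C; then 2 M aq. HCl, 50 °C
Reagents that add atoms: none
Why: One equivalent of KOt-Bu ionises only C6 of 11, the carbon between the two ketones, and this diketonate attacks the ester carbonyl C1 through carbon and expels methoxide, which at once deprotonates the far more acidic 2-acyl-1,3-dione 12, so the Claisen (Dieckmann) condensation is drawn to the cyclised triketonate. The closest known reaction types are the Dieckmann cyclisation of 5,7-diketo esters to 2-acylcyclohexane-1,3-diones, the Claisen cyclisation of triketo esters to acylphloroglucinols and the Lacey–Dieckmann closure of 3-acyltetramic acids, and the aromatisation that follows is an acid-catalysed beta-elimination of the aldol-dehydration kind. Ring A closes in the favoured 6-(enolendo)-exo-trig mode. In warm aqueous acid the ring enol of 12 expels the silyloxy group from ring carbon 5, which lies beta to both ring carbonyls, and the cyclohexenedione formed tautomerises irreversibly to the resorcinol, so no oxidant is needed; no stereocentre is created and the racemic one of 11 is erased. The step needs C- over O-acylation and ring closure before loss of the silyloxy group: only C-acylation ends in the stabilised triketonate, and once C6 is ionised no base strong enough to deprotonate C2 or C4 remains, so an E1cB loss of silanolate to an open-chain (E)-enoate or (E)-enone that could no longer cyclise is held back.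

Step 7
Reactants: 13 1-(2,6-dihydroxyphenyl)-9-(3,4-dimethoxyphenyl)nonan-1-one
Product: 14 malabaricone C, 1-(2,6-dihydroxyphenyl)-9-(3,4-dihydroxyphenyl)nonan-1-one
Conditions: BBr3 (6 equiv), CH2Cl2, −78 °C to rt; then MeOH, H2O
Reagents that add atoms: none
Why: Lewis-acid ether cleavage by BBr3 (boron binds each methoxy oxygen and bromide attacks the methyl group in an SN2 step) should free the catechol of ring B, while the hydrogen-bonded aryl ketone and the resorcinol hydroxyls are only held as borates that methanol and water hydrolyse.

Compound list
1 | veratrole (1,2-dimethoxybenzene) | COc1ccccc1OC | starting material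
2 | monomethyl azelate (9-methoxy-9-oxononanoic acid) | COC(=O)CCCCCCCC(=O)O | starting material
3 | methyl 9-chloro-9-oxononanoate (formed in the flask) | COC(=O)CCCCCCCC(=O)Cl | intermediate
4 | methyl 9-(3,4-dimethoxyphenyl)-9-oxononanoate | COC(=O)CCCCCCCC(=O)c1ccc(OC)c(OC)c1 | intermediate
5 | methyl 9-(3,4-dimethoxyphenyl)nonanoate | COC(=O)CCCCCCCCc1ccc(OC)c(OC)c1 | intermediate
6 | 9-(3,4-dimethoxyphenyl)-N-methoxy-N-methylnonanamide (formed in the flask) | CON(C)C(=O)CCCCCCCCc1ccc(OC)c(OC)c1 | intermediate
7 | 10-(3,4-dimethoxyphenyl)decan-2-one | CC(=O)CCCCCCCCc1ccc(OC)c(OC)c1 | intermediate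
8 | 3-(tert-butyldimethylsilyloxy)glutaric anhydride (achiral) | CC(C)(C)[Si](C)(C)OC1CC(=O)OC(=O)C1 | starting material
9 | rac-3-(tert-butyldimethylsilyloxy)-5-methoxy-5-oxopentanoic acid | COC(=O)CC(O[Si](C)(C)C(C)(C)C)CC(=O)O | intermediate
10 | methyl rac-3-(tert-butyldimethylsilyloxy)-5-chloro-5-oxopentanoate (formed in the flask) | COC(=O)CC(O[Si](C)(C)C(C)(C)C)CC(=O)Cl | intermediate
11 | methyl rac-3-(tert-butyldimethylsilyloxy)-15-(3,4-dimethoxyphenyl)-5,7-dioxopentadecanoate | COC(=O)CC(O[Si](C)(C)C(C)(C)C)CC(=O)CC(=O)CCCCCCCCc1ccc(OC)c(OC)c1 | intermediate
12 | 5-(tert-butyldimethylsilyloxy)-2-[9-(3,4-dimethoxyphenyl)nonanoyl]cyclohexane-1,3-dione (formed in the flask, present as its enolate, drawn as the triketone) | COc1ccc(CCCCCCCCC(=O)C2C(=O)CC(O[Si](C)(C)C(C)(C)C)CC2=O)cc1OC | intermediate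
13 | 1-(2,6-dihydroxyphenyl)-9-(3,4-dimethoxyphenyl)nonan-1-one | COc1ccc(CCCCCCCCC(=O)c2c(O)cccc2O)cc1OC | intermediate
14 | malabaricone C, 1-(2,6-dihydroxyphenyl)-9-(3,4-dihydroxyphenyl)nonan-1-one (no stereocentre) | O=C(CCCCCCCCc1ccc(O)c(O)c1)c1c(O)cccc1O | target

Total step count: 7 steps.
Longest linear sequence: 6 steps (steps 1, 2, 3, 5, 6 and 7); step 4 is a one-step side branch that joins in step 5.

Steps most likely to fail

Step 6. The silyloxy group may be lost by base-induced elimination before the ring has closed, which would leave an open-chain unsaturated diketo ester of the wrong geometry for closure, or the cyclised dione may resist elimination and aromatisation. The fallback uses known chemistry and buys ring A instead of building it. It sets out from Weinreb amide 6, isolated by working up step 3 before MeMgBr is added. 1,3-Dimethoxybenzene is lithiated between its two methoxy groups (n-BuLi, THF, 0 °C to rt) to give 2,6-dimethoxyphenyllithium F1. F1 adds to 6 (THF, −78 to 0 °C) and, after acidic work-up, should give 1-(2,6-dimethoxyphenyl)-9-(3,4-dimethoxyphenyl)nonan-1-one F2. BBr3 (excess, CH2Cl2, −78 °C to rt) should then cleave all four methyl ethers, and the route is rejoined at target 14.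

Step 5. O-acylation of the enolate, a second acylation, or ketene formation and elimination of the silyloxy group in the acid chloride may erode the C-acylation. The fallback replaces the crossed Claisen acylation by aldol addition and oxidation. It sets out from half-ester 9. BH3·SMe2 (THF, 0 °C) should reduce the free acid selectively to methyl rac-3-(tert-butyldimethylsilyloxy)-5-hydroxypentanoate F3. Dess–Martin periodinane should give the aldehyde methyl rac-3-(tert-butyldimethylsilyloxy)-5-oxopentanoate F4. One equivalent of the lithium enolate of 7 (LiN(i-Pr)2, THF, −78 °C) adds to F4 to give the aldol methyl 3-(tert-butyldimethylsilyloxy)-15-(3,4-dimethoxyphenyl)-5-hydroxy-7-oxopentadecanoate F5, a diastereomer mixture of no consequence. A second Dess–Martin oxidation of the beta-hydroxy ketone returns to the route at diketo ester 11.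

Step 3. Incomplete aminolysis of the ester would let MeMgBr add twice to the ester that is left, so that over-addition to a tertiary alcohol competes with ketone formation. The fallback goes through the carboxylate and sets out from ester 5. LiOH (THF/H2O, rt) gives 9-(3,4-dimethoxyphenyl)nonanoic acid F6. MeLi (2.2 equiv, THF, 0 °C) converts F6 into the dilithium gem-diolate, which cannot add further. A Me3SiCl quench followed by aqueous acid returns to the route at methyl ketone 7.

Further compounds
F1 | step 6 | 2,6-dimethoxyphenyllithium | [Li]c1c(OC)cccc1OC
F2 | step 6 | 1-(2,6-dimethoxyphenyl)-9-(3,4-dimethoxyphenyl)nonan-1-one | COc1ccc(CCCCCCCCC(=O)c2c(OC)cccc2OC)cc1OC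
F3 | step 5 | methyl rac-3-(tert-butyldimethylsilyloxy)-5-hydroxypentanoate | COC(=O)CC(O[Si](C)(C)C(C)(C)C)CCO
F4 | step 5 | methyl rac-3-(tert-butyldimethylsilyloxy)-5-oxopentanoate | COC(=O)CC(O[Si](C)(C)C(C)(C)C)CC=O
F5 | step 5 | methyl 3-(tert-butyldimethylsilyloxy)-15-(3,4-dimethoxyphenyl)-5-hydroxy-7-oxopentadecanoate (racemic diastereomer mixture) | COC(=O)CC(O[Si](C)(C)C(C)(C)C)CC(O)CC(=O)CCCCCCCCc1ccc(OC)c(OC)c1
F6 | step 3 | 9-(3,4-dimethoxyphenyl)nonanoic acid | OC(=O)CCCCCCCCc1ccc(OC)c(OC)c1
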